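**Plan**

1. Atom numbers used in the text: C1 = CMe2, C2 = CHBr, C3 = CH2, C4 = CHCl, C5 = ring carbon carrying the alkylidene, C6 = CHCl next to C1, C7 = exocyclic =CH, C8 = CH2Br (IUPAC names carry their own locants).
2. Retrosynthesis: C8–Br, C4–Cl and C6–Cl are cut first (each from C–O, with inversion at C4 and C6), then the ring bond C5–C6 (C5≡C7 alkyne plus C6 aldehyde), then C2–Br (from C2–OH with inversion, on the open chain), last C3–C4 (aldol of a methyl ynone with an aldehyde).
3. Enabling feature: in ring C1–C6 the unit C6(X)–C5(=C7H–C8) has the vinylic H on C7 cis to the heteroatom-bearing C6. This is the retron of a syn addition of H and a C6 carbonyl carbon across a C5≡C7 triple bond; C6 is non-enolisable because C1 is quaternary.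
4. Forward: the C6–C1–C2 aldehyde and the C3–C8 ynone are joined by aldol, C4 is reduced, Br is placed on C2, and the only ring is closed by rhodium-catalysed, hydrogen-mediated alkyne–aldehyde reductive cyclization of the open-chain 6-ynal. The two ring chlorides and the allylic bromide follow.
5. Stereochemistry: C2 from a catalytic asymmetric aldol, C4 from hydroxyl-directed 1,3-anti reduction, C6 from the all-equatorial chair of the metallacycle (Br on C2 as anchor). Each centre is then inverted once by halide (SN2); the alkene geometry comes from the syn addition.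

Key step: step 8

Assumption: the antipode of ProPhenol (2,6-bis{[2-(hydroxydiphenylmethyl)pyrrolidin-1-yl]methyl}-4-methylphenol) that gives (R)-6 is taken to be (S,S); if the sense of induction is the opposite with this acceptor, (R,R)-ProPhenol is used.

**Step 1**
Reactants: 1 methyl 3-hydroxy-2,2-dimethylpropanoate
Product: 2 methyl 2,2-dimethyl-3-oxopropanoate
Conditions: TEMPO (10 mol %), PhI(OAc)2, CH2Cl2, rt
Reagents that add atoms: none
Why: Oxoammonium-mediated (TEMPO/PhI(OAc)2) oxidation of the primary neopentyl alcohol should stop at the aldehyde, which cannot enolise because C1 is quaternary.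

**Step 2**
Reactants: 3 tert-butyldimethyl(prop-2-yn-1-yloxy)silane
Product: 5 5-[(tert-butyldimethylsilyl)oxy]pent-3-yn-2-one, via lithium acetylide 4 (not isolated)
Conditions: n-BuLi, THF, −78 °C; then MeC(O)N(OMe)Me, −78 → 0 °C; aq. NH4Cl
Reagents that add atoms: N-methoxy-N-methylacetamide, CC(=O)N(C)OC
Why: Weinreb ketone synthesis: the lithium acetylide adds once to the N-methoxy-N-methylamide, and the chelated tetrahedral adduct collapses to the methyl ynone only on work-up.

**Step 3**
Reactants: 2 methyl 2,2-dimethyl-3-oxopropanoate; 5 5-[(tert-butyldimethylsilyl)oxy]pent-3-yn-2-one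
Product: 6 methyl (3R)-8-[(tert-butyldimethylsilyl)oxy]-3-hydroxy-2,2-dimethyl-5-oxooct-6-ynoate
Conditions: (S,S)-ProPhenol (10 mol %), Et2Zn (20 mol %), 4 Å molecular sieves, THF, 0 °C
Reagents that add atoms: none
Why: Direct catalytic asymmetric aldol addition of a methyl ynone by a dinuclear zinc–ProPhenol complex: the CH3 of 5 is the only enolisable site, aldehyde 2 is α-quaternary and non-enolisable, and the chiral zinc enolate should add to one aldehyde face to set C2 as R.

**Step 4**
Reactants: 6 methyl (3R)-8-[(tert-butyldimethylsilyl)oxy]-3-hydroxy-2,2-dimethyl-5-oxooct-6-ynoate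
Product: 7 methyl (3R,5R)-8-[(tert-butyldimethylsilyl)oxy]-3,5-dihydroxy-2,2-dimethyloct-6-ynoate
Conditions: Me4NBH(OAc)3, MeCN/AcOH, −30 °C
Reagents that add atoms: none
Why: Evans–Saksena hydroxyl-directed reduction: the acetoxyborohydride bound to the C2 oxygen should deliver hydride intramolecularly through a chair transition state to give the 1,3-anti diol (C4 R) without touching ester or alkyne.

**Step 5**
Reactants: 7 methyl (3R,5R)-8-[(tert-butyldimethylsilyl)oxy]-3,5-dihydroxy-2,2-dimethyloct-6-ynoate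
Product: 8 methyl (3R,5R)-8-[(tert-butyldimethylsilyl)oxy]-3-hydroxy-2,2-dimethyl-5-[(triethylsilyl)oxy]oct-6-ynoate
Conditions: Et3SiCl, imidazole, CH2Cl2, −40 °C
Reagents that add atoms: chlorotriethylsilane, CC[Si](Cl)(CC)CC
Why: Kinetically selective silylation: the propargylic C4 hydroxyl should react, while the C2 hydroxyl, flanked by the quaternary C1, should not at this temperature.

**Step 6**
Reactants: 8 methyl (3R,5R)-8-[(tert-butyldimethylsilyl)oxy]-3-hydroxy-2,2-dimethyl-5-[(triethylsilyl)oxy]oct-6-ynoate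
Product: 10 methyl (3S,5R)-3-bromo-8-[(tert-butyldimethylsilyl)oxy]-2,2-dimethyl-5-[(triethylsilyl)oxy]oct-6-ynoate, via C2 triflate 9 (not isolated)
Conditions: Tf2O, 2,6-lutidine, CH2Cl2, −78 °C; then n-Bu4NBr, −78 °C → rt
Reagents that add atoms: tetrabutylammonium bromide, CCCC[N+](CCCC)(CCCC)CCCC.[Br-]
Why: Triflation followed by SN2 displacement with bromide should invert C2 (R to S), as in known halide and azide displacements of neopentylic secondary triflates; the ester on C1 disfavours ionisation and 1,2-shift, and the weakly basic bromide limits E2.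

**Step 7**
Reactants: 10 methyl (3S,5R)-3-bromo-8-[(tert-butyldimethylsilyl)oxy]-2,2-dimethyl-5-[(triethylsilyl)oxy]oct-6-ynoate
Product: 11 (3S,5R)-3-bromo-8-[(tert-butyldimethylsilyl)oxy]-2,2-dimethyl-5-[(triethylsilyl)oxy]oct-6-ynal
Conditions: i-Bu2AlH, CH2Cl2, −78 °C; then aq. potassium sodium tartrate
Reagents that add atoms: none
Why: Partial reduction of a hindered α,α-disubstituted ester with i-Bu2AlH should stop at the aluminium hemiacetal and give the aldehyde on work-up; the β-bromide cannot eliminate because C1 has no hydrogen.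

**Step 8**
Reactants: 11 (3S,5R)-3-bromo-8-[(tert-butyldimethylsilyl)oxy]-2,2-dimethyl-5-[(triethylsilyl)oxy]oct-6-ynal
Product: 12 (1R,3S,5R,6Z)-3-bromo-6-{2-[(tert-butyldimethylsilyl)oxy]ethylidene}-2,2-dimethyl-5-[(triethylsilyl)oxy]cyclohexan-1-ol
Conditions: [Rh(cod)2]OTf (5 mol %), BIPHEP [2,2'-bis(diphenylphosphino)-1,1'-biphenyl] (5 mol %), 2-naphthoic acid (10 mol %), H2 (1 atm), ClCH2CH2Cl, 40 °C
Reagents that add atoms: none
Why: Cationic monovalent rhodium carrying the bisphosphine binds the C5≡C7 alkyne and the C6 aldehyde of 11 and couples them oxidatively to an oxarhodacyclopentene, which creates the C5–C6 ring bond; acid-assisted hydrogenolysis of the Rh–O and Rh–C7 bonds by H2 then releases 12 and returns the catalyst. The closest known reaction type is the rhodium-catalysed hydrogen-mediated reductive cyclization of acetylenic aldehydes, the hydrogen analogue of nickel/silane ynal cyclizations. The cyclohexane ring closes in the 6-exo-dig mode, and since C6 and H are delivered to the same side of the triple bond the exocyclic alkene has H cis to C6 and C8 cis to C4, as in the target. The new stereocentre C6 is controlled by a chair-like transition state in which the forming C6–O bond must lie in the plane of the metallacycle (equatorial); with the C2 bromide and the C4 silyloxy group also equatorial the hydroxyl comes out cis to both (C6 R), whereas the competing chair would place Br and OSiEt3 1,3-diaxial. The step needs chemoselectivity for C–C coupling over plain hydrogenation of the alkyne, which the acid co-catalyst and the gem-dimethyl (Thorpe–Ingold) effect at C1 should secure, and tolerance of the secondary C–Br bond, which is why a rhodium/H2 system is used in place of zerovalent nickel. It also needs facial selectivity at the aldehyde, which the equatorial C2 bromide, installed beforehand on the chain, secures as a conformational anchor.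

**Step 9**
Reactants: 12 (1R,3S,5R,6Z)-3-bromo-6-{2-[(tert-butyldimethylsilyl)oxy]ethylidene}-2,2-dimethyl-5-[(triethylsilyl)oxy]cyclohexan-1-ol
Product: 13 tert-butyl({(2E)-2-[(2S,4S,6R)-4-bromo-2-chloro-3,3-dimethyl-6-[(triethylsilyl)oxy]cyclohexylidene]ethyl}oxy)dimethylsilane
Conditions: PPh3, Cl3CC(O)CCl3, CH2Cl2, 0 → 40 °C
Reagents that add atoms: hexachloroacetone, ClC(Cl)(Cl)C(=O)C(Cl)(Cl)Cl
Why: Appel-type chlorination: chloride should displace the equatorial C6 alkoxyphosphonium with inversion (R to S); the equatorial C–O bond lies in the alkene plane, so SN1 and SN2′ paths lack orbital overlap, and E2 is impossible because neither C1 nor C5 bears hydrogen.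

**Step 10**
Reactants: 13 tert-butyl({(2E)-2-[(2S,4S,6R)-4-bromo-2-chloro-3,3-dimethyl-6-[(triethylsilyl)oxy]cyclohexylidene]ethyl}oxy)dimethylsilane
Product: 14 (1R,2E,3S,5S)-5-bromo-2-{2-[(tert-butyldimethylsilyl)oxy]ethylidene}-3-chloro-4,4-dimethylcyclohexan-1-ol
Conditions: PPTS (cat.), MeOH/CH2Cl2, 0 °C
Reagents that add atoms: none
Why: Acid-catalysed methanolysis should remove the triethylsilyl ether much faster than the tert-butyldimethylsilyl ether, and the neopentylic C6 chloride should not solvolyse at 0 °C.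

**Step 11**
Reactants: 14 (1R,2E,3S,5S)-5-bromo-2-{2-[(tert-butyldimethylsilyl)oxy]ethylidene}-3-chloro-4,4-dimethylcyclohexan-1-ol
Product: 15 tert-butyl({(2E)-2-[(2S,4S,6S)-4-bromo-2,6-dichloro-3,3-dimethylcyclohexylidene]ethyl}oxy)dimethylsilane
Conditions: PPh3, Cl3CC(O)CCl3, CH2Cl2, 0 °C → rt
Reagents that add atoms: hexachloroacetone, ClC(Cl)(Cl)C(=O)C(Cl)(Cl)Cl
Why: Second Appel-type chlorination: chloride should attack the equatorial allylic C4 alkoxyphosphonium from the axial direction with inversion (R to S), giving the cis-4,6-dichloride and relieving the allylic 1,3-strain between the C4 oxygen and C8; this reagent class converts secondary allylic alcohols without allylic transposition.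

**Step 12**
Reactants: 15 tert-butyl({(2E)-2-[(2S,4S,6S)-4-bromo-2,6-dichloro-3,3-dimethylcyclohexylidene]ethyl}oxy)dimethylsilane
Product: 16 (1E,2S,4S,6S)-4-bromo-1-(2-bromoethylidene)-2,6-dichloro-3,3-dimethylcyclohexane
Conditions: Ph3PBr2, CH2Cl2, 0 °C → rt
Reagents that add atoms: triphenylphosphine dibromide, Br[P+](c1ccccc1)(c1ccccc1)c1ccccc1.[Br-]
Why: Direct conversion of a primary silyl ether into a bromide with Ph3PBr2 (silyl transfer to bromide, then SN2 on the alkoxyphosphonium at the unhindered allylic CH2); no stereocentre is touched and the secondary chlorides should exchange far more slowly.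

**Compound list**

1 | methyl 3-hydroxy-2,2-dimethylpropanoate | COC(=O)C(C)(C)CO | starting material
2 | methyl 2,2-dimethyl-3-oxopropanoate | COC(=O)C(C)(C)C=O | intermediate
3 | tert-butyldimethyl(prop-2-yn-1-yloxy)silane | C#CCO[Si](C)(C)C(C)(C)C | starting material
4 | lithium 3-[(tert-butyldimethylsilyl)oxy]prop-1-yn-1-ide (not isolated) | [Li]C#CCO[Si](C)(C)C(C)(C)C | intermediate
5 | 5-[(tert-butyldimethylsilyl)oxy]pent-3-yn-2-one | CC(=O)C#CCO[Si](C)(C)C(C)(C)C | intermediate
6 | methyl (3R)-8-[(tert-butyldimethylsilyl)oxy]-3-hydroxy-2,2-dimethyl-5-oxooct-6-ynoate | COC(=O)C(C)(C)[C@H](O)CC(=O)C#CCO[Si](C)(C)C(C)(C)C | intermediate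
7 | methyl (3R,5R)-8-[(tert-butyldimethylsilyl)oxy]-3,5-dihydroxy-2,2-dimethyloct-6-ynoate (1,3-anti diol) | COC(=O)C(C)(C)[C@H](O)C[C@@H](O)C#CCO[Si](C)(C)C(C)(C)C | intermediate
8 | methyl (3R,5R)-8-[(tert-butyldimethylsilyl)oxy]-3-hydroxy-2,2-dimethyl-5-[(triethylsilyl)oxy]oct-6-ynoate | COC(=O)C(C)(C)[C@H](O)C[C@@H](O[Si](CC)(CC)CC)C#CCO[Si](C)(C)C(C)(C)C | intermediate
9 | methyl (3R,5R)-8-[(tert-butyldimethylsilyl)oxy]-2,2-dimethyl-5-[(triethylsilyl)oxy]-3-{[(trifluoromethyl)sulfonyl]oxy}oct-6-ynoate (not isolated) | COC(=O)C(C)(C)[C@H](OS(=O)(=O)C(F)(F)F)C[C@@H](O[Si](CC)(CC)CC)C#CCO[Si](C)(C)C(C)(C)C | intermediate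
10 | methyl (3S,5R)-3-bromo-8-[(tert-butyldimethylsilyl)oxy]-2,2-dimethyl-5-[(triethylsilyl)oxy]oct-6-ynoate | COC(=O)C(C)(C)[C@@H](Br)C[C@@H](O[Si](CC)(CC)CC)C#CCO[Si](C)(C)C(C)(C)C | intermediate
11 | (3S,5R)-3-bromo-8-[(tert-butyldimethylsilyl)oxy]-2,2-dimethyl-5-[(triethylsilyl)oxy]oct-6-ynal | O=CC(C)(C)[C@@H](Br)C[C@@H](O[Si](CC)(CC)CC)C#CCO[Si](C)(C)C(C)(C)C | intermediate
12 | (1R,3S,5R,6Z)-3-bromo-6-{2-[(tert-butyldimethylsilyl)oxy]ethylidene}-2,2-dimethyl-5-[(triethylsilyl)oxy]cyclohexan-1-ol (Br, OSiEt3 and OH all cis; C8 cis to C4) | CC1(C)[C@@H](Br)C[C@@H](O[Si](CC)(CC)CC)/C(=C\CO[Si](C)(C)C(C)(C)C)[C@H]1O | intermediate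
13 | tert-butyl({(2E)-2-[(2S,4S,6R)-4-bromo-2-chloro-3,3-dimethyl-6-[(triethylsilyl)oxy]cyclohexylidene]ethyl}oxy)dimethylsilane (C6–Cl trans to Br and OSiEt3) | CC1(C)[C@@H](Br)C[C@@H](O[Si](CC)(CC)CC)/C(=C\CO[Si](C)(C)C(C)(C)C)[C@@H]1Cl | intermediate
14 | (1R,2E,3S,5S)-5-bromo-2-{2-[(tert-butyldimethylsilyl)oxy]ethylidene}-3-chloro-4,4-dimethylcyclohexan-1-ol | CC1(C)[C@@H](Br)C[C@@H](O)/C(=C\CO[Si](C)(C)C(C)(C)C)[C@@H]1Cl | intermediate
15 | tert-butyl({(2E)-2-[(2S,4S,6S)-4-bromo-2,6-dichloro-3,3-dimethylcyclohexylidene]ethyl}oxy)dimethylsilane | CC1(C)[C@@H](Br)C[C@H](Cl)/C(=C\CO[Si](C)(C)C(C)(C)C)[C@@H]1Cl | intermediate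
16 | (1E,2S,4S,6S)-4-bromo-1-(2-bromoethylidene)-2,6-dichloro-3,3-dimethylcyclohexane | CC1(C)[C@@H](Br)C[C@H](Cl)/C(=C\CBr)[C@@H]1Cl | target

Total step count: 12. Longest linear sequence: 11 steps (1 → 2 → 6 → 7 → 8 → 10 → 11 → 12 → 13 → 14 → 15 → 16); the branch 3 → 5 is one step.

**Steps most likely to fail**

Step 8 (key step). Plain hydrogenation of the alkyne or the aldehyde may outrun oxidative coupling at the hindered aldehyde. Facial selectivity at C6 may also erode, because allylic 1,3-strain between the equatorial C4 silyloxy group and C8 offsets part of the penalty of the diaxial chair. The fallback sets out from 11 and comes back at 12. Intramolecular alkyne hydroacylation with [Rh(dppe)]2(BF4)2 in acetone at rt (acyl–rhodium hydride, cis addition across the alkyne, 6-exo closure) should give (3S,5R,6E)-3-bromo-6-{2-[(tert-butyldimethylsilyl)oxy]ethylidene}-2,2-dimethyl-5-[(triethylsilyl)oxy]cyclohexan-1-one F1, with the same C5–C6 bond and alkene geometry. Luche reduction (NaBH4, CeCl3·7H2O, MeOH, −78 °C), with axial hydride delivery on the ring face free of axial groups, should then give the equatorial alcohol 12. Ring closure and C6 stereocontrol are thereby decoupled.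

Step 9. Backside displacement at the neopentylic C6 may be slow, so that silyl ether cleavage by the halophosphonium reagent or leakage into allylic transposition competes. The fallback sets out from 12 and comes back at 13. Activation and displacement are separated: ClCH2SO2Cl and pyridine in CH2Cl2 at 0 °C should give the isolable (1R,3S,5R,6E)-3-bromo-6-{2-[(tert-butyldimethylsilyl)oxy]ethylidene}-2,2-dimethyl-5-[(triethylsilyl)oxy]cyclohexyl chloromethanesulfonate F2. LiCl in DMF at 60 °C should then displace this with inversion to give 13. The sulfonate-then-external-halide tactic is the one used for neopentylic secondary alcohols beside gem-dimethyl groups. This is still an SN2 inversion at C6: the stereochemical parity of the route forces a single inversion there, and no fundamentally different known approach was found.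

Step 6. E2 loss of the triflate to the C2=C3 alkene, or ionisation with 1,2-shift, may compete with SN2 at the neopentylic C2. The fallback sets out from 8 and comes back at 10. Saponification (LiOH, THF/H2O) should give (3R,5R)-8-[(tert-butyldimethylsilyl)oxy]-3-hydroxy-2,2-dimethyl-5-[(triethylsilyl)oxy]oct-6-ynoic acid F3. Carboxyl activation (PhSO2Cl, pyridine, 0 °C) should close it, with retention at C2, to (4R)-4-{(2R)-5-[(tert-butyldimethylsilyl)oxy]-2-[(triethylsilyl)oxy]pent-3-yn-1-yl}-3,3-dimethyloxetan-2-one F4. MgBr2·OEt2 in Et2O should open this β-lactone by strain-driven alkyl–oxygen cleavage with inversion to (3S,5R)-3-bromo-8-[(tert-butyldimethylsilyl)oxy]-2,2-dimethyl-5-[(triethylsilyl)oxy]oct-6-ynoic acid F5. Me3SiCHN2 in MeOH/toluene should then give ester 10.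

**Further compounds**

F1 | step 8 | (3S,5R,6E)-3-bromo-6-{2-[(tert-butyldimethylsilyl)oxy]ethylidene}-2,2-dimethyl-5-[(triethylsilyl)oxy]cyclohexan-1-one | CC1(C)[C@@H](Br)C[C@@H](O[Si](CC)(CC)CC)/C(=C\CO[Si](C)(C)C(C)(C)C)C1=O
F2 | step 9 | (1R,3S,5R,6E)-3-bromo-6-{2-[(tert-butyldimethylsilyl)oxy]ethylidene}-2,2-dimethyl-5-[(triethylsilyl)oxy]cyclohexyl chloromethanesulfonate | CC1(C)[C@@H](Br)C[C@@H](O[Si](CC)(CC)CC)/C(=C\CO[Si](C)(C)C(C)(C)C)[C@H]1OS(=O)(=O)CCl
F3 | step 6 | (3R,5R)-8-[(tert-butyldimethylsilyl)oxy]-3-hydroxy-2,2-dimethyl-5-[(triethylsilyl)oxy]oct-6-ynoic acid | OC(=O)C(C)(C)[C@H](O)C[C@@H](O[Si](CC)(CC)CC)C#CCO[Si](C)(C)C(C)(C)C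
F4 | step 6 | (4R)-4-{(2R)-5-[(tert-butyldimethylsilyl)oxy]-2-[(triethylsilyl)oxy]pent-3-yn-1-yl}-3,3-dimethyloxetan-2-one | CC1(C)C(=O)O[C@@H]1C[C@@H](O[Si](CC)(CC)CC)C#CCO[Si](C)(C)C(C)(C)C
F5 | step 6 | (3S,5R)-3-bromo-8-[(tert-butyldimethylsilyl)oxy]-2,2-dimethyl-5-[(triethylsilyl)oxy]oct-6-ynoic acid | OC(=O)C(C)(C)[C@@H](Br)C[C@@H](O[Si](CC)(CC)CC)C#CCO[Si](C)(C)C(C)(C)C
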